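Abbreviation used throughout: TBS = tert-butyldimethylsilyl. Flavone numbering: ring C is O1–C2–C3–C4–C4a–C8a, ring A the fused benzene ring, ring B the aryl group on C2, and C11 the CH2 on C3.

## The problem

Target 14 is a flavone: benzene ring A fused to 4-pyranone ring C, with catechol ring B on C2 and, on C3, a methylene carbon (C11) that carries a prenyl ether. There is no stereocentre and no alkene geometry to set, so nothing in the molecule can or must exert stereocontrol; the difficulty lies in building a ring C whose C2=C3 double bond is fully substituted, and in doing so around sensitive groups. C3 must bear a carbon at the alcohol oxidation level, which excludes the standard flavone syntheses that leave hydrogen or oxygen at C3 unless a later C–C bond formation is added. The prenyl ether is the most fragile group: it ionises under Brønsted or Lewis acid, is cleaved by quinone oxidants and boron halides, and loses its alkene on hydrogenation, so acid-promoted chromone closures and benzyl, methyl or acetal protection of the phenols are ruled out. Before ring C exists, the C11–O bond also sits β to a carbonyl group and can be lost by elimination. Four phenols must be free at the end, two of them as an oxidisable catechol. The feature that opens a short route is ring A: its oxygens at C5, C7 and C8a are the 1,3,5-pattern of phloroglucinol 10, whose three ring CH carbons and three hydroxyls are equivalent, so acylation at any carbon followed by closure through either neighbouring hydroxyl gives one and the same chromone and leaves the other two hydroxyls as 5-OH and 7-OH. Ring A can thus be brought in unprotected, and all remaining atoms (C2, C3, C4, C11, the ether and ring B) fit into a single β-keto ester.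

## Retrosynthesis

**14 to 13.** Only the two O–Si bonds of ring B are cut. Silyl ethers are chosen because fluoride is the one deprotection that leaves an allylic ether, a pyranone and free phenols alone; hydrogenolysis, boron halides and aqueous acid all threaten the prenyl group. Ring A needs no deprotection because it is never protected. The forward step must be buffered so that the catechol is not left as a phenoxide in air.

**13 to 9 and 10.** The bonds C4–C4a and O1–C2 are cut, which removes ring C and divides the flavone at the ring fusion into phloroglucinol 10 and the acyclic β-keto ester 9. Compared with cuts at O1–C8a, C3–C4 or C2–C1', this one needs no halogen or leaving group on ring A, no protection of ring A, and no later change of oxidation level, since C4 is at the acid level and C2 at the ketone level in 9 and the product is the flavone itself. The forward reaction is a thermal, acid-free annulation. Ester 9 sheds its tert-butoxy group as the alcohol to give aroylketene 11, a ring carbon of 10 is acylated to give diketone 12, and an ortho hydroxyl closes onto the aroyl ketone with loss of water. The step must favour carbon over oxygen acylation and must keep water away from the ketene; regiochemistry is settled by symmetry.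

**9 to 6 and 3.** The C2–C3 bond (flavone numbering), i.e. the ketone-to-α-carbon bond, is cut as a crossed Claisen condensation between acid 6, activated as imidazolide 7, and lithium enolate 8 of ester 3. This delivers C11 and its ether already attached to the nucleophile. Attaching C11 later by alkoxymethylation of a preformed β-keto ester enolate would suffer from O-alkylation and would need an acid-derived α-halo ether. The forward step needs low temperature, because 8 is a β-alkoxy enolate, and excess enolate, because the heterocycle released from 7 and the product 9 are both more acidic than 3.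

**3 to 1 and 2.** The C11–O ether bond is cut as an oxa-Michael addition of prenyl alcohol 1 to tert-butyl acrylate 2. A Williamson etherification on a β-oxygenated propanoate would invite elimination, whereas the conjugate addition runs with catalytic base and forms the bond in the direction in which it is stable. The tert-butyl ester is chosen here because it later serves as the thermal ketene trigger.

**6 to 4.** The silyl groups are removed retrosynthetically to reach 3,4-dihydroxybenzoic acid 4; forward, exhaustive silylation gives silyl ester 5, and mild hydrolysis frees the acid 6.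

## Roads not taken

**Alternative 1:** The cuts are C2–C1' and C3–C11 on an intact chromone. 5,7-Bis(silyloxy)chromone A1 would take up the ring B Grignard reagent A2 under CuBr·SMe2 catalysis with Me3SiCl, and the silyl enol ether formed would be alkylated at C3 by chloromethyl prenyl ether A3 with ZnBr2, giving trans-flavanone A4 in one flask.
- Merits: two C–C bonds are formed in one operation at low temperature, and ring B and the ether side chain can be varied independently. In modularity this road is better than the chosen one.
- Weak points: A4 is one oxidation level below the target. Its two stereocentres would have to be destroyed again by a C2–C3 dehydrogenation, and the usual reagents for that (quinone oxidants, iodine in dimethyl sulfoxide, selenium dioxide) are the ones that attack a prenyl ether or its allylic positions. An enolate-based dehydrogenation would compete with β-elimination of the ring oxygen. A3 is an α-chloro ether that must be made under acidic conditions from an acid-sensitive allylic alcohol, and ZnBr2 is a Lewis acid in contact with the prenyl ether and the peri 5-silyloxy group. A1 needs its own preparation and four silyl groups in all.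
- Comparison: against the modularity of this road, the chosen plan arrives directly at the flavone oxidation level, uses ring A unprotected, and needs about half the steps.

**Alternative 2:** The cut is C3–C4. Aldehyde A5, a 2-(1-arylpropargyloxy)benzaldehyde, would be turned by a thiazolium-derived carbene (K2CO3) into a Breslow intermediate that adds to the internal alkyne carbon and closes ring C as 3-methyleneflavanone A6.
- Merits: the closure is catalytic, metal-free, atom-economic and runs near room temperature, which is milder than a thermolysis at 150 °C. The exocyclic enone of A6 is a Michael acceptor to which prenyl alcohol 1 could in principle be added, converging on a flavanone of the constitution of A4.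
- Weak points: A6 lacks the ether oxygen and is at the wrong oxidation level. Under base the exocyclic double bond tends to migrate into the ring, leaving a 3-methyl group that no longer accepts an alcohol. The oxa-Michael addition is reversible, and after it the dehydrogenation problem of Alternative 1 returns. A5 requires etherification of a hindered, chelated phenol with a benzylic and propargylic secondary alcohol, and its C2–H is acidic enough for alkyne-to-allene isomerisation under the reaction conditions.
- Comparison: the mildness of the carbene step is conceded. The chosen plan carries the ether through the ring closure, needs no redox adjustment, and is much shorter.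

**Alternative 3:** The cut is O1–C8a. In diketone A7, which carries a 2,4,6-trifluorophenyl ketone as latent ring A, the enolate oxygen of the ring B ketone (K2CO3, N,N-dimethylformamide) would displace an ortho fluoride and give 5,7-difluoroflavone A8.
- Merits: this closure has strong precedent, runs at low temperature, involves no water-sensitive intermediate, uses the same symmetry argument (two equivalent ortho fluorides), and gives the flavone oxidation level directly. As a ring closure it is probably more reliable than the thermal annulation, and this is conceded.
- Weak points: A8 has fluorine where the target has oxygen at C5 and C7. Two further substitutions by an oxygen nucleophile are needed, the second slowed by the donor introduced in the first, with a nucleophile that can also add at C2 and open ring C. The resulting ethers and the allyl ethers of ring B must then be removed with zerovalent palladium beside a prenyl ether, which is itself allylic. A7 requires C-acylation of a β-alkoxy ketone enolate by a doubly ortho-substituted aroyl electrophile.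
- Comparison: against the safer closure, the chosen plan takes all three ring A oxygens from phloroglucinol 10, needs no C–F to C–O exchange, and ends with a single deprotection.

Key step: step 4

Assumption: phloroglucinol 10 is used anhydrous (the commercial dihydrate is dried first), because water would intercept the ketene; keto ester 9 is a racemic keto/enol mixture whose stereocentre is erased in step 4.

## Route

**Step 1**
Reactants: 1 3-methylbut-2-en-1-ol (prenyl alcohol); 2 tert-butyl acrylate
Product: 3 tert-butyl 3-[(3-methylbut-2-en-1-yl)oxy]propanoate
Conditions: 1 (2 equiv), KOt-Bu (5 mol %), THF, 0 °C → rt; AcOH quench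
Reagents that add atoms: none
Why: Base-catalysed oxa-Michael addition; the ester enolate formed is reprotonated by more 1 so the alkoxide turns over, the tert-butyl ester cannot transesterify, and excess 1 holds back acrylate oligomerisation.

**Step 2**
Reactants: 4 3,4-dihydroxybenzoic acid
Product: 6 3,4-bis(tert-butyldimethylsilyloxy)benzoic acid, via silyl ester 5 (not isolated)
Conditions: TBSCl (3.5 equiv), imidazole, DMF, rt; then AcOH/THF/H2O, rt
Reagents that add atoms: tert-butyldimethylsilyl chloride, CC(C)(C)[Si](C)(C)Cl
Why: Imidazole-promoted silylation of both phenols and the acid, then selective hydrolysis of the much more labile silyl ester in aqueous acetic acid, which leaves aryl silyl ethers intact.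

**Step 3**
Reactants: 6 3,4-bis(tert-butyldimethylsilyloxy)benzoic acid; 3 tert-butyl 3-[(3-methylbut-2-en-1-yl)oxy]propanoate
Product: 9 racemic tert-butyl 3-[3,4-bis(tert-butyldimethylsilyloxy)phenyl]-2-{[(3-methylbut-2-en-1-yl)oxy]methyl}-3-oxopropanoate, via acyl imidazole 7 (not isolated), via lithium enolate 8 (not isolated)
Conditions: 6, 1,1'-carbonyldiimidazole (1.1 equiv), THF, rt, then Ar purge to expel CO2; 3 (3.3 equiv), lithium diisopropylamide (3.2 equiv), THF, −78 °C; solution of 7 added, −78 → −40 °C; AcOH quench at −78 °C
Reagents that add atoms: 1,1'-carbonyldiimidazole, O=C(n1ccnc1)n1ccnc1; lithium diisopropylamide, [Li]N(C(C)C)C(C)C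
Why: Crossed Claisen condensation of a preformed ester enolate with an acyl imidazole; the excess of 8 absorbs the protons of liberated imidazole and of the more acidic product, and at −78 °C the β-alkoxy enolate does not yet expel alkoxide. The imidazolyl group of 7 comes from 1,1'-carbonyldiimidazole and the lithium of 8 from lithium diisopropylamide, and both are lost again on the way to 9, whose atoms all come from 6 and 3. The stereocentre at the α-carbon forms racemic and is removed in step 4.

**Step 4**
Reactants: 9 racemic tert-butyl 3-[3,4-bis(tert-butyldimethylsilyloxy)phenyl]-2-{[(3-methylbut-2-en-1-yl)oxy]methyl}-3-oxopropanoate; 10 phloroglucinol (benzene-1,3,5-triol)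
Product: 13 2-[3,4-bis(tert-butyldimethylsilyloxy)phenyl]-5,7-dihydroxy-3-{[(3-methylbut-2-en-1-yl)oxy]methyl}-4H-chromen-4-one, via aroylketene 11 (not isolated), via acylphloroglucinol 12 (not isolated)
Conditions: 9 added slowly to anhydrous 10 (3 equiv) in diglyme at 150 °C under a slow Ar stream that carries off t-BuOH and H2O
Reagents that add atoms: none
Why: The enol of 9 loses tert-butanol near 150 °C to give aroylketene 11, the known thermal behaviour of tert-butyl β-keto esters. Phloroglucinol adds to 11 through oxygen reversibly (the aryl β-keto ester returns to the ketene) and through a ring carbon irreversibly, so material drains into acylphloroglucinol 12 and the C4–C4a bond is made. In 12 an ortho hydroxyl attacks the aroyl carbonyl in a 6-exo-trig closure and the hemiketal loses water to the conjugated pyranone, making O1–C2 and closing ring C. The closest known reaction is the uncatalysed thermal condensation of phloroglucinol with β-keto esters, α-substituted ones included, to 5,7-dihydroxychromones and flavones (Mentzer pyrone synthesis). No stereocentre is formed and the one in 9 becomes sp2. Carbon over oxygen acylation is secured by the reversibility of the ester, regiochemistry by the threefold symmetry of 10, and single annulation by the excess of 10 and the deactivating, hydrogen-bonded carbonyl of the product. The absence of acid keeps the coumarin-forming Pechmann pathway closed and spares the prenyl and silyl ethers; slow addition keeps the ketene dilute against dimerisation, and the gas stream removes the water that would otherwise hydrolyse 11.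

**Step 5**
Reactants: 13 2-[3,4-bis(tert-butyldimethylsilyloxy)phenyl]-5,7-dihydroxy-3-{[(3-methylbut-2-en-1-yl)oxy]methyl}-4H-chromen-4-one
Product: 14 2-(3,4-dihydroxyphenyl)-5,7-dihydroxy-3-{[(3-methylbut-2-en-1-yl)oxy]methyl}-4H-chromen-4-one (ophioglonol prenyl ether)
Conditions: tetrabutylammonium fluoride (2.4 equiv), AcOH (2.4 equiv), THF, 0 °C → rt, Ar
Reagents that add atoms: none
Why: Fluoride-induced cleavage of aryl silyl ethers, driven by the Si–F bond and the phenoxide leaving group; acetic acid protonates the phenoxides so the catechol is not exposed to base and air, and neither the allylic ether nor the pyranone reacts.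

## Compound list

1 | 3-methylbut-2-en-1-ol (prenyl alcohol) | CC(C)=CCO | starting material
2 | tert-butyl acrylate | C=CC(=O)OC(C)(C)C | starting material
3 | tert-butyl 3-[(3-methylbut-2-en-1-yl)oxy]propanoate | CC(C)=CCOCCC(=O)OC(C)(C)C | intermediate
4 | 3,4-dihydroxybenzoic acid | O=C(O)c1ccc(O)c(O)c1 | starting material
5 | tert-butyldimethylsilyl 3,4-bis(tert-butyldimethylsilyloxy)benzoate | CC(C)(C)[Si](C)(C)OC(=O)c1ccc(O[Si](C)(C)C(C)(C)C)c(O[Si](C)(C)C(C)(C)C)c1 | intermediate (not isolated)
6 | 3,4-bis(tert-butyldimethylsilyloxy)benzoic acid | O=C(O)c1ccc(O[Si](C)(C)C(C)(C)C)c(O[Si](C)(C)C(C)(C)C)c1 | intermediate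
7 | [3,4-bis(tert-butyldimethylsilyloxy)phenyl](1H-imidazol-1-yl)methanone | O=C(c1ccc(O[Si](C)(C)C(C)(C)C)c(O[Si](C)(C)C(C)(C)C)c1)n1ccnc1 | intermediate (not isolated)
8 | lithium enolate of 3 (lithium 1-tert-butoxy-3-[(3-methylbut-2-en-1-yl)oxy]prop-1-en-1-olate) | CC(C)=CCOCC=C(O[Li])OC(C)(C)C | intermediate (not isolated)
9 | racemic tert-butyl 3-[3,4-bis(tert-butyldimethylsilyloxy)phenyl]-2-{[(3-methylbut-2-en-1-yl)oxy]methyl}-3-oxopropanoate | CC(C)=CCOCC(C(=O)OC(C)(C)C)C(=O)c1ccc(O[Si](C)(C)C(C)(C)C)c(O[Si](C)(C)C(C)(C)C)c1 | intermediate
10 | phloroglucinol (benzene-1,3,5-triol) | Oc1cc(O)cc(O)c1 | starting material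
11 | 2-[3,4-bis(tert-butyldimethylsilyloxy)benzoyl]-3-[(3-methylbut-2-en-1-yl)oxy]prop-1-en-1-one (aroylketene) | CC(C)=CCOCC(=C=O)C(=O)c1ccc(O[Si](C)(C)C(C)(C)C)c(O[Si](C)(C)C(C)(C)C)c1 | intermediate (not isolated)
12 | racemic 1-[3,4-bis(tert-butyldimethylsilyloxy)phenyl]-2-{[(3-methylbut-2-en-1-yl)oxy]methyl}-3-(2,4,6-trihydroxyphenyl)propane-1,3-dione | CC(C)=CCOCC(C(=O)c1c(O)cc(O)cc1O)C(=O)c1ccc(O[Si](C)(C)C(C)(C)C)c(O[Si](C)(C)C(C)(C)C)c1 | intermediate (not isolated)
13 | 2-[3,4-bis(tert-butyldimethylsilyloxy)phenyl]-5,7-dihydroxy-3-{[(3-methylbut-2-en-1-yl)oxy]methyl}-4H-chromen-4-one | CC(C)=CCOCc1c(-c2ccc(O[Si](C)(C)C(C)(C)C)c(O[Si](C)(C)C(C)(C)C)c2)oc2cc(O)cc(O)c2c1=O | intermediate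
14 | 2-(3,4-dihydroxyphenyl)-5,7-dihydroxy-3-{[(3-methylbut-2-en-1-yl)oxy]methyl}-4H-chromen-4-one (ophioglonol prenyl ether) | CC(C)=CCOCc1c(-c2ccc(O)c(O)c2)oc2cc(O)cc(O)c2c1=O | target

## Step count and risks

Total steps: 5. Longest linear sequence: 4 (steps 2, 3, 4, 5 from 4; equally steps 1, 3, 4, 5 from 1).

**Step 4 (key step).** Three things are most likely to go wrong. The first is loss of prenyl alcohol by β-elimination from 9 or 12 at 150 °C, since the C11–O bond is β to two carbonyl groups until ring C has formed. The second is hydrolysis of the ketene by the water set free in the cyclodehydration, followed by decarboxylation. The third is carbon acylation that is too slow, so that the ketene dimerises or the silyl groups begin to move to the excess triphenol. Changes of solvent, temperature or heating mode would be tried first.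

The fallback takes the ether out of the thermal step; it sets out from imidazolide 7 and returns to the route at target 14. tert-Butyl propionate, deprotonated with lithium diisopropylamide at −78 °C, would be acylated by 7 to give racemic tert-butyl 3-[3,4-bis(tert-butyldimethylsilyloxy)phenyl]-2-methyl-3-oxopropanoate F1. The same thermal condensation with 10, now an α-methyl case with nothing β to the carbonyls that can leave and therefore open to forcing, should give 2-[3,4-bis(tert-butyldimethylsilyloxy)phenyl]-5,7-dihydroxy-3-methyl-4H-chromen-4-one F2. Acetylation (Ac2O, pyridine, 4-dimethylaminopyridine) would give the 5,7-diacetate F3, in which ring A is deactivated. Radical bromination (N-bromosuccinimide, azobisisobutyronitrile, PhCF3, 80 °C) would then give the 3-(bromomethyl)flavone F4, and Ag2O-promoted etherification with prenyl alcohol 1 in CH2Cl2 the prenyl ether diacetate F5. Finally, K2CO3 in degassed methanol under argon, with an AcOH quench, should remove the acetates and the aryl silyl ethers together and give 14.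

**Step 3.** The most likely failure is proton transfer outrunning acylation. Imidazole and the product quench 8, and if the mixture must be warmed to complete the reaction, the β-alkoxy enolate can expel lithium prenyloxide and return acrylate. The fallback replaces acylation by aldol addition and oxidation; it sets out from enolate 8 and returns at 9. Commercial 3,4-dihydroxybenzaldehyde would be silylated (TBSCl, imidazole, DMF) to 3,4-bis(tert-butyldimethylsilyloxy)benzaldehyde F6. Addition of 8 to F6 at −78 °C, which is fast and forms no acidic product, should give the β-hydroxy ester F7 as a racemic diastereomer mixture. Dess–Martin periodinane buffered with NaHCO3 in CH2Cl2 would then oxidise F7 to 9.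

**Step 5.** The most likely failure is oxidation of the catechol during or after desilylation, or loss of the polar tetraphenol on separation from ammonium and silicon residues. The fallback traps the phenols before isolation; it sets out from 13 and returns at 14. After the fluoride treatment, acetic anhydride and pyridine would be added to the same flask, giving the tetraacetate F8 of the target, a stable compound that can be chromatographed or crystallised. Methanolysis with catalytic K2CO3 in degassed methanol at 0 °C under argon, followed by acidification with AcOH, should then liberate 14 with only a volatile by-product.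

## Further compounds

F1 | step 4 | racemic tert-butyl 3-[3,4-bis(tert-butyldimethylsilyloxy)phenyl]-2-methyl-3-oxopropanoate | CC(C(=O)OC(C)(C)C)C(=O)c1ccc(O[Si](C)(C)C(C)(C)C)c(O[Si](C)(C)C(C)(C)C)c1
F2 | step 4 | 2-[3,4-bis(tert-butyldimethylsilyloxy)phenyl]-5,7-dihydroxy-3-methyl-4H-chromen-4-one | Cc1c(-c2ccc(O[Si](C)(C)C(C)(C)C)c(O[Si](C)(C)C(C)(C)C)c2)oc2cc(O)cc(O)c2c1=O
F3 | step 4 | 5,7-diacetoxy-2-[3,4-bis(tert-butyldimethylsilyloxy)phenyl]-3-methyl-4H-chromen-4-one | Cc1c(-c2ccc(O[Si](C)(C)C(C)(C)C)c(O[Si](C)(C)C(C)(C)C)c2)oc2cc(OC(C)=O)cc(OC(C)=O)c2c1=O
F4 | step 4 | 5,7-diacetoxy-3-(bromomethyl)-2-[3,4-bis(tert-butyldimethylsilyloxy)phenyl]-4H-chromen-4-one | BrCc1c(-c2ccc(O[Si](C)(C)C(C)(C)C)c(O[Si](C)(C)C(C)(C)C)c2)oc2cc(OC(C)=O)cc(OC(C)=O)c2c1=O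
F5 | step 4 | 5,7-diacetoxy-2-[3,4-bis(tert-butyldimethylsilyloxy)phenyl]-3-{[(3-methylbut-2-en-1-yl)oxy]methyl}-4H-chromen-4-one | CC(C)=CCOCc1c(-c2ccc(O[Si](C)(C)C(C)(C)C)c(O[Si](C)(C)C(C)(C)C)c2)oc2cc(OC(C)=O)cc(OC(C)=O)c2c1=O
F6 | step 3 | 3,4-bis(tert-butyldimethylsilyloxy)benzaldehyde | O=Cc1ccc(O[Si](C)(C)C(C)(C)C)c(O[Si](C)(C)C(C)(C)C)c1
F7 | step 3 | tert-butyl 3-[3,4-bis(tert-butyldimethylsilyloxy)phenyl]-3-hydroxy-2-{[(3-methylbut-2-en-1-yl)oxy]methyl}propanoate (racemic, both diastereomers) | CC(C)=CCOCC(C(=O)OC(C)(C)C)C(O)c1ccc(O[Si](C)(C)C(C)(C)C)c(O[Si](C)(C)C(C)(C)C)c1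
F8 | step 5 | 5,7-diacetoxy-2-(3,4-diacetoxyphenyl)-3-{[(3-methylbut-2-en-1-yl)oxy]methyl}-4H-chromen-4-one | CC(C)=CCOCc1c(-c2ccc(OC(C)=O)c(OC(C)=O)c2)oc2cc(OC(C)=O)cc(OC(C)=O)c2c1=O
A1 | alternative 1 | 5,7-bis(tert-butyldimethylsilyloxy)-4H-chromen-4-one | O=c1ccoc2cc(O[Si](C)(C)C(C)(C)C)cc(O[Si](C)(C)C(C)(C)C)c12
A2 | alternative 1 | [3,4-bis(tert-butyldimethylsilyloxy)phenyl]magnesium bromide | CC(C)(C)[Si](C)(C)Oc1ccc([Mg]Br)cc1O[Si](C)(C)C(C)(C)C
A3 | alternative 1 | 1-(chloromethoxy)-3-methylbut-2-ene (chloromethyl prenyl ether) | CC(C)=CCOCCl
A4 | alternative 1 | racemic trans-2-[3,4-bis(tert-butyldimethylsilyloxy)phenyl]-5,7-bis(tert-butyldimethylsilyloxy)-3-{[(3-methylbut-2-en-1-yl)oxy]methyl}chroman-4-one (one enantiomer drawn) | CC(C)=CCOC[C@@H]1C(=O)c2c(O[Si](C)(C)C(C)(C)C)cc(O[Si](C)(C)C(C)(C)C)cc2O[C@H]1c1ccc(O[Si](C)(C)C(C)(C)C)c(O[Si](C)(C)C(C)(C)C)c1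
A5 | alternative 2 | racemic 2-{1-[3,4-bis(tert-butyldimethylsilyloxy)phenyl]prop-2-yn-1-yloxy}-4,6-bis(tert-butyldimethylsilyloxy)benzaldehyde | C#CC(Oc1cc(O[Si](C)(C)C(C)(C)C)cc(O[Si](C)(C)C(C)(C)C)c1C=O)c1ccc(O[Si](C)(C)C(C)(C)C)c(O[Si](C)(C)C(C)(C)C)c1
A6 | alternative 2 | racemic 2-[3,4-bis(tert-butyldimethylsilyloxy)phenyl]-5,7-bis(tert-butyldimethylsilyloxy)-3-methylenechroman-4-one | C=C1C(=O)c2c(O[Si](C)(C)C(C)(C)C)cc(O[Si](C)(C)C(C)(C)C)cc2OC1c1ccc(O[Si](C)(C)C(C)(C)C)c(O[Si](C)(C)C(C)(C)C)c1
A7 | alternative 3 | racemic 1-[3,4-bis(allyloxy)phenyl]-2-{[(3-methylbut-2-en-1-yl)oxy]methyl}-3-(2,4,6-trifluorophenyl)propane-1,3-dione | CC(C)=CCOCC(C(=O)c1c(F)cc(F)cc1F)C(=O)c1ccc(OCC=C)c(OCC=C)c1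
A8 | alternative 3 | 2-[3,4-bis(allyloxy)phenyl]-5,7-difluoro-3-{[(3-methylbut-2-en-1-yl)oxy]methyl}-4H-chromen-4-one | CC(C)=CCOCc1c(-c2ccc(OCC=C)c(OCC=C)c2)oc2cc(F)cc(F)c2c1=O
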